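## The problem

The target **22** is a 2,3,4-trisubstituted tetrahydrofuran. Its atoms are called here O1, C2 (bearing the 4-hydroxyphenyl group), C3 (bearing the acetoxymethyl carbon C3a), C4 (bearing the exocyclic carbinol carbon C4a with its acetate and 4-methoxyphenyl group) and C5 (the ring CH2). There is only one ring, so the difficulty lies in four contiguous stereocentres: (2R,3S,4R) in an all-trans array on the ring, and (S) at C4a outside it. C2 and C3 stand in an aldol relationship (oxygen on C2, a one-carbon oxygenated branch on C3) and can be set together. C4 is adjacent to C3 and can be steered by it, and it becomes epimerisable once C4a is a carbonyl. C4a sits on a freely rotating bond, so substrate control cannot be trusted there and a reagent-controlled step is needed. The two side arms must be told apart, C3a ending as a primary acetate and C4a as a secondary benzylic acetate. The sensitive groups are the 4-methoxybenzylic acetate (easily ionised), the benzylic C2–O1 ether para to a phenol (quinone-methide opening under base, ionisation under acid, hydrogenolysis) and the acetates (migration, cleavage). The late steps must therefore be mild and the free phenol must appear last. The feature that opens the route is at C4: it carries two one-carbon oxygenated groups, C5 (bonded to O1) and C4a (bonded to its own oxygen). Joining C5 to the C4a oxygen gives a 3-substituted oxetane in which C4 is no longer stereogenic, so C4 can be created by opening that oxetane with the C2 oxygen.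

## Retrosynthesis

**22 to 21 to 20.** The phenol is traced to its triisopropylsilyl ether **21** (O–Si bond) and the secondary acetate to carbinol **20** (O–acyl bond). A benzyl ether was rejected because hydrogenolysis would compete with the benzylic C2–O1 and C4a–O bonds. An acyl group was rejected because it could not be told from the two acetates. The forward steps must acetylate one hindered secondary alcohol and then free the phenol without acetyl transfer.

**20 to 19 to 18 to 15 + 16.** The C4a–aryl bond is cut, giving aldehyde **15** and 4-methoxyphenylmagnesium bromide **16**, used as its titanium derivative **17**. Cutting C4–C4a instead would need a C4 carbanion with a β-oxygen in the ring, which would eliminate. Because C4a lies outside the ring, its configuration is not left to the addition: the epimeric carbinols **18** are oxidised to ketone **19** and the (S)-centre is set by catalyst-controlled reduction. This costs two steps but replaces an uncertain Felkin-type bias with a predictable one. It also places C4 next to a carbonyl, where the ring configuration can be corrected by equilibration. The addition must distinguish an aldehyde from an acetate and must not enolise an α-branched aldehyde, hence titanium.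

**15 to 14.** Only the oxidation state changes. Alcohol **14** already holds the three ring stereocentres and the two arms in different states (C3a as the final acetate, C4a as free CH2OH), so no protecting group has to be moved.

**14 to 13 (key disconnection).** The ring bond O1–C5 is cut and C5 is reconnected to the oxygen on C4a, giving oxetane **13**.
- Cutting O1–C2 instead would mean substitution at an electron-rich benzylic carbinol, which runs through the cation and endangers the C2 configuration.
- Cutting a ring C–C bond builds more skeleton but must create two or three stereocentres at once.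
- The O1–C5 cut leaves every bond to the stereocentres intact, removes the ring and one stereocentre, and uses an oxetane unit that can be bought.

The forward reaction must be an intramolecular oxetane opening by the C2 hydroxyl that selects one of two diastereotopic methylenes. The only other oxygen nucleophile, the C3a hydroxyl, is therefore already capped as the acetate the target needs.

**13 to 12 to 11.** Removing the acetyl group gives diol **12**, whose primary carbinol is traced to the imide carbonyl of aldol adduct **11**. The forward steps are hydride cleavage of the auxiliary and a primary-selective acetylation. The latter is what differentiates the two arms of the target, since the second arm is still locked in the oxetane.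

**11 to 6 + 8.** The C2–C3 bond is an aldol bond. Cutting it gives imide **6** and aldehyde **8**, two achiral carbon fragments plus a recoverable auxiliary, and both stereocentres arise in one step. The required syn pattern (2,3-trans in the ring) is what the boron enolate of an oxazolidinone imide delivers; the (R)-benzyl auxiliary gives the (2R,3R) adduct. Alkylating a preformed aldol with an oxetan-3-yl electrophile would be the reverse order, but such secondary electrophiles alkylate poorly, so the oxetane rides on the enolate component.

**6 to 3 + 4; 3 to 2 to 1; 8 to 7.** The N–acyl bond of **6** is cut into oxazolidinone **4** and carboxylate **3**. The acid is handled as its lithium salt because free oxetanylacetic acids tend to isomerise to lactones. Salt **3** comes from ester **2**, the hydrogenation product of commercial ylidene ester **1**. Aldehyde **8** is the silyl ether of 4-hydroxybenzaldehyde **7**.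

## Roads not taken

**Alternative 1:** The C3–C4 bond is cut. Precursor A1 tethers an enol ether (future C3=C3a) and an (E)-4-methoxystyrene (future C4=C4a) through O1 and C5. Constant-current anodic oxidation (carbon anode, LiClO4, 2,6-lutidine, methanol) would couple the two olefins through a radical cation, forming C3–C4 and the ring. Methanol caps C3a as a dimethyl acetal and C4a as a methyl ether, giving A2.
- Merits: both aryl rings and every skeletal carbon are in place at the key step, a C–C bond and the ring form together, and A1 is only an etherification away from simple pieces. In convergence this road is better than the chosen one, which attaches the anisyl ring after the ring is made.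
- Weak points: C4a arises by methanol capture of a benzylic cation with no facial control, and as a methyl ether. Turning it into the (S)-acetate means oxidising back to the ketone and doing the same asymmetric reduction as the chosen plan. The C3a acetal needs acidic hydrolysis, reduction and acetylation next to an ionisable benzylic ether. The enol ether, the anisyl styrene, the silyloxyarene and the doubly activated C2–H all lie in a narrow oxidation window. The 2,3-trans/3,4-trans outcome rests on a kinetically controlled radical-cation cyclisation steered only by C2.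
- Against its convergence the chosen plan sets auxiliary-controlled C2/C3, a correctable C4, and side arms that emerge differentiated at the right oxidation levels.

**Alternative 2:** The C4–C5 bond is cut. Precursor A3 is the methoxymethyl ether of an anti homoallylic alcohol carrying the acetoxymethyl branch and an (E)-4-methoxystyryl group, with the phenol as an acetate. BF3·OEt2 in acetic acid would unmask an O1=CH2 oxocarbenium ion; attack by styrene carbon C4 forms C4–C5 and the ring, and acetate captures the 4-methoxybenzylic cation at C4a to give triacetate A4. Selective removal of the aryl acetate would then finish.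
- Merits: this is clearly the shortest road, since C5 comes from a formaldehyde equivalent and the C4a acetate is installed in the ring-forming step. In step economy it beats the chosen plan.
- Weak points: C4a is set by capture of a planar, long-lived cation, and the product acetate can re-ionise in the same medium, so a C4a epimer mixture is the likely result. A 2-oxonia-Cope shift of the oxocarbenium ion would break C2–C3 and give a more stable aryl-conjugated oxocarbenium ion, eroding the C2/C3 configuration. The benzylic C2–O bond is itself exposed to BF3. The final differentiation of three acetates must spare a solvolysis-prone benzylic one.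
- Against its brevity the chosen plan sets reagent control at C4a and a ring closure in which no cation is generated at any stereocentre.

**Alternative 3:** The C2–C3 bond is cut. Precursor A5 is a 2-aryl-4,5-dihydro-1,3-dioxepine carrying a 1-(4-methoxyphenyl)vinyl group at the future C4. Me3SiOTf would ionise the acetal C–O bond on the enol-ether side, and the enolate carbon would recombine with the aryl oxocarbenium carbon. This contracts the seven-membered ring to the all-trans tetrahydrofuran-3-carbaldehyde A6.
- Merits: C2–C3 and two stereocentres form in one step under control of a single stereocentre, the trans arrangement is the thermodynamic one, the C3a aldehyde is one reduction and acetylation from the target arm, and the anisyl carbons are present from the start. In bond-forming efficiency this is at least as good as the chosen plan.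
- Weak points: the 1-arylvinyl group is an electron-rich 1,1-disubstituted styrene, itself a nucleophile toward the oxocarbenium ion and prone to cationic oligomerisation under Me3SiOTf. The lone stereocentre of A5 must be made enantioselectively and the enol ether placed on one specific side of the ring. The vinyl group must later be cleaved oxidatively to the aryl ketone and reduced asymmetrically, so the endgame is no shorter.
- Against its convergence the chosen plan sets an absolute configuration that rests on a well-understood auxiliary aldol, and a key step free of acid-sensitive olefins.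

Key step: step 8

Assumption: the (R)-enantiomer of the phosphoric acid in step 8 is taken as the one matched to the substrate's own preference; if the pairing proves mismatched, the (S)-enantiomer is used with no other change.

## Steps

Step 1
Reactants: 1 methyl 2-(oxetan-3-ylidene)acetate
Product: 2 methyl 2-(oxetan-3-yl)acetate
Conditions: H2 (1 atm), 10% Pd/C, EtOAc, rt
Reagents that add atoms: none
Why: Heterogeneous catalytic hydrogenation of an exocyclic α,β-unsaturated ester; the saturated oxetane has no benzylic or allylic C–O bond and should survive Pd/C at atmospheric pressure.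

Step 2
Reactants: 2 methyl 2-(oxetan-3-yl)acetate
Product: 3 lithium 2-(oxetan-3-yl)acetate
Conditions: LiOH·H2O (1.0 equiv), THF/H2O, 0 °C to rt; concentrate, dry by toluene azeotrope
Reagents that add atoms: lithium hydroxide, [Li+].[OH-]
Why: Ester saponification; the product is kept as the lithium salt because the free oxetanylacetic acid can lactonise by attack of the acid on the ring, whereas the carboxylate is stable and is the species needed in step 3.

Step 3
Reactants: 3 lithium 2-(oxetan-3-yl)acetate; 4 (R)-4-benzyl-2-oxazolidinone
Product: 6 (R)-4-benzyl-3-[2-(oxetan-3-yl)acetyl]oxazolidin-2-one, via 2-(oxetan-3-yl)acetic pivalic anhydride 5 (not isolated)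
Conditions: PivCl, THF, −20 °C; then 4, Et3N, LiCl, −20 °C to rt
Reagents that add atoms: pivaloyl chloride, CC(C)(C)C(Cl)=O (its acyl group is carried only by intermediate 5; none of its atoms reach 6)
Why: Mixed-anhydride N-acylation of an oxazolidinone: the carboxylate and pivaloyl chloride give anhydride 5 and LiCl, and the oxazolidinone, activated by LiCl and Et3N, attacks the unhindered non-pivaloyl carbonyl.

Step 4
Reactants: 7 4-hydroxybenzaldehyde
Product: 8 4-(triisopropylsilyloxy)benzaldehyde
Conditions: TIPSCl, imidazole, DMF, rt
Reagents that add atoms: triisopropylsilyl chloride, CC(C)[Si](Cl)(C(C)C)C(C)C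
Why: Standard silylation of a phenol; the bulky aryl silyl ether should withstand boron enolates, hydrides, mild acid and aryl-metal reagents and leaves with fluoride at the end.

Step 5
Reactants: 6 (R)-4-benzyl-3-[2-(oxetan-3-yl)acetyl]oxazolidin-2-one; 8 4-(triisopropylsilyloxy)benzaldehyde
Product: 11 (R)-4-benzyl-3-[(2R,3R)-3-hydroxy-2-(oxetan-3-yl)-3-[4-(triisopropylsilyloxy)phenyl]propanoyl]oxazolidin-2-one, via dibutylboron (Z)-enolate 9 (not isolated), via dibutylboron aldolate 10 (not isolated)
Conditions: Bu2BOTf, iPr2NEt, CH2Cl2, −78 to 0 °C; then 8, −78 to 0 °C; then pH 7 buffer, MeOH, 30% H2O2, 0 °C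
Reagents that add atoms: dibutylboron triflate, CCCCB(CCCC)OS(=O)(=O)C(F)(F)F (its Bu2B unit is carried only by intermediates 9 and 10; none of its atoms reach 11)
Why: Evans syn-aldol reaction: soft enolisation gives the (Z)-boron enolate 9, which adds to the aldehyde through a closed chair (Zimmerman–Traxler) transition state with the auxiliary carbonyl turned away, so the (R)-benzyl group selects the enolate face and both new centres (the future C2 and C3) arise as the (2R,3R) syn pair; oxidative work-up cleaves aldolate 10.

Step 6
Reactants: 11 (R)-4-benzyl-3-[(2R,3R)-3-hydroxy-2-(oxetan-3-yl)-3-[4-(triisopropylsilyloxy)phenyl]propanoyl]oxazolidin-2-one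
Product: 12 (1R,2S)-2-(oxetan-3-yl)-1-[4-(triisopropylsilyloxy)phenyl]propane-1,3-diol
Conditions: LiBH4, MeOH (1 equiv), THF, 0 °C
Reagents that add atoms: none
Why: Reductive cleavage of the N-acyl oxazolidinone with LiBH4 at the more electrophilic exocyclic carbonyl gives the primary alcohol without touching either stereocentre (the descriptor at the oxetanyl-bearing carbon changes only through priority); auxiliary 4 is recovered.

Step 7
Reactants: 12 (1R,2S)-2-(oxetan-3-yl)-1-[4-(triisopropylsilyloxy)phenyl]propane-1,3-diol
Product: 13 (2S,3R)-3-hydroxy-2-(oxetan-3-yl)-3-[4-(triisopropylsilyloxy)phenyl]propyl acetate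
Conditions: AcCl (1.05 equiv), 2,4,6-collidine, CH2Cl2, −78 °C
Reagents that add atoms: acetyl chloride, CC(Cl)=O
Why: Selective acylation of a primary alcohol over a hindered secondary benzylic one with acetyl chloride and a non-nucleophilic pyridine base at low temperature; it installs the final C3a acetate and leaves the C2 hydroxyl as the only nucleophile for step 8.

Step 8
Reactants: 13 (2S,3R)-3-hydroxy-2-(oxetan-3-yl)-3-[4-(triisopropylsilyloxy)phenyl]propyl acetate
Product: 14 [(2R,3S,4S)-4-(hydroxymethyl)-2-[4-(triisopropylsilyloxy)phenyl]oxolan-3-yl]methyl acetate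
Conditions: (R)-3,3'-bis(2,4,6-triisopropylphenyl)-1,1'-binaphthyl-2,2'-diyl hydrogen phosphate (10 mol%), 4 Å molecular sieves, toluene (0.05 M), 40 °C
Reagents that add atoms: none
Why: The phosphoric acid activates the oxetane oxygen by protonation or hydrogen bonding while its P=O oxygen accepts the C2 hydroxyl proton, and the benzylic oxygen displaces the activated C–O bond at one oxetane methylene in an SN2 process (inversion at that CH2, which leaves no trace), driven irreversibly by release of the four-ring strain. The closest known reaction type is the acid-catalysed intramolecular opening of 3-substituted oxetanes by a tethered hydroxyl to give 3-(hydroxymethyl)tetrahydrofurans, including desymmetrisations by chiral phosphoric acids. The one ring formed, the tetrahydrofuran, closes in a 5-exo-tet mode: O1 bonds to C5 and the C5–O bond that breaks lies outside the new ring. C2 and C3 are untouched, since the C2–O bond stays intact, so the aldol configuration is carried over unchanged. The new stereocentre C4 is created without any bond to it being made or broken, purely by which of its two diastereotopic CH2O arms becomes C5; its controlling element is the adjacent C3 centre, because in the fused bicyclic transition state the arm left behind as C4a is staggered away from the C3 acetoxymethyl group on the path to 14 and eclipsed with it on the other, and the chiral pocket of the catalyst is meant to add to this bias. The step needs chemoselectivity for the C2 hydroxyl and diastereotopic-group selectivity: the first is secured by the substrate, whose only free hydroxyl is at C2 (the acetate carbonyl could reach the oxetane only through a seven-membered ring), and by the mildness of the acid, which should not ionise the electron-rich benzylic alcohol. Any C4 epimer is not lost, because C4 becomes α to a carbonyl in 15 and 19 and can be equilibrated to the all-trans arrangement.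

Step 9
Reactants: 14 [(2R,3S,4S)-4-(hydroxymethyl)-2-[4-(triisopropylsilyloxy)phenyl]oxolan-3-yl]methyl acetate
Product: 15 [(2R,3S,4R)-4-formyl-2-[4-(triisopropylsilyloxy)phenyl]oxolan-3-yl]methyl acetate
Conditions: Dess–Martin periodinane, NaHCO3, CH2Cl2, 0 °C to rt
Reagents that add atoms: none
Why: Dess–Martin oxidation of a primary alcohol under buffered, non-basic conditions, which should leave the α-stereocentre C4, the acetate and the silyl ether intact (the C4 descriptor changes only through priority).

Step 10
Reactants: 15 [(2R,3S,4R)-4-formyl-2-[4-(triisopropylsilyloxy)phenyl]oxolan-3-yl]methyl acetate; 16 4-methoxyphenylmagnesium bromide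
Product: 18 [(2R,3S,4R)-4-[hydroxy(4-methoxyphenyl)methyl]-2-[4-(triisopropylsilyloxy)phenyl]oxolan-3-yl]methyl acetate (both C4a epimers), via 4-methoxyphenyltitanium triisopropoxide 17 (not isolated)
Conditions: 16, ClTi(OiPr)3, THF, −78 to −20 °C; then 15, −78 to 0 °C; aq. NH4Cl
Reagents that add atoms: chlorotitanium triisopropoxide, CC(C)O[Ti](Cl)(OC(C)C)OC(C)C (its Ti(OiPr)3 unit is carried only by intermediate 17; none of its atoms reach 18)
Why: Transmetalation of the Grignard reagent gives the weakly basic aryltitanium 17, which adds to aldehydes but not to acetates and should not enolise the α-branched aldehyde; the carbinol centre is not controlled here and both epimers are carried on.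

Step 11
Reactants: 18 [(2R,3S,4R)-4-[hydroxy(4-methoxyphenyl)methyl]-2-[4-(triisopropylsilyloxy)phenyl]oxolan-3-yl]methyl acetate (both C4a epimers)
Product: 19 [(2R,3S,4R)-4-(4-methoxybenzoyl)-2-[4-(triisopropylsilyloxy)phenyl]oxolan-3-yl]methyl acetate
Conditions: Dess–Martin periodinane, NaHCO3, CH2Cl2, rt
Reagents that add atoms: none
Why: Dess–Martin oxidation of the benzylic carbinols erases the uncontrolled centre and merges both epimers into one ketone; C4 is now α to the carbonyl, where the all-trans arrangement is also the thermodynamically preferred one.

Step 12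
Reactants: 19 [(2R,3S,4R)-4-(4-methoxybenzoyl)-2-[4-(triisopropylsilyloxy)phenyl]oxolan-3-yl]methyl acetate
Product: 20 [(2R,3S,4R)-4-[(S)-hydroxy(4-methoxyphenyl)methyl]-2-[4-(triisopropylsilyloxy)phenyl]oxolan-3-yl]methyl acetate
Conditions: (R)-2-methyl-CBS-oxazaborolidine (B-methyl oxazaborolidine from (R)-diphenylprolinol, 0.5 equiv), BH3·SMe2, THF, −20 °C; MeOH quench
Reagents that add atoms: none
Why: Corey–Bakshi–Shibata reduction: the ketone binds the catalyst–borane complex with the aryl group as the larger substituent and hydride is delivered within the complex to one face, the (R)-catalyst giving the (S)-carbinol (the mirror image of the acetophenone outcome with the (S)-catalyst); the acetate is inert to borane at this temperature.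

Step 13
Reactants: 20 [(2R,3S,4R)-4-[(S)-hydroxy(4-methoxyphenyl)methyl]-2-[4-(triisopropylsilyloxy)phenyl]oxolan-3-yl]methyl acetate
Product: 21 [(2R,3S,4R)-4-[(S)-acetoxy(4-methoxyphenyl)methyl]-2-[4-(triisopropylsilyloxy)phenyl]oxolan-3-yl]methyl acetate
Conditions: Ac2O, pyridine, 4-(dimethylamino)pyridine (cat.), CH2Cl2, 0 °C to rt
Reagents that add atoms: acetic anhydride, CC(=O)OC(C)=O
Why: Acetylation of the secondary alcohol by nucleophilic catalysis under basic, non-ionising conditions; the C–O bond at C4a is not broken, so its configuration is retained, and the phenol is still silylated.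

Step 14
Reactants: 21 [(2R,3S,4R)-4-[(S)-acetoxy(4-methoxyphenyl)methyl]-2-[4-(triisopropylsilyloxy)phenyl]oxolan-3-yl]methyl acetate
Product: 22 [(2R,3S,4R)-4-[(S)-acetoxy(4-methoxyphenyl)methyl]-2-(4-hydroxyphenyl)oxolan-3-yl]methyl acetate (CNP0231272.1)
Conditions: Bu4NF, AcOH (1:1), THF, 0 °C
Reagents that add atoms: none
Why: Fluoride cleavage of the aryl silyl ether; buffering with acetic acid keeps the released phenoxide protonated, which should prevent acetyl transfer to the phenol and quinone-methide opening of the benzylic C2–O1 bond.

## Compound list

1 | methyl 2-(oxetan-3-ylidene)acetate | COC(=O)C=C1COC1 | starting material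
2 | methyl 2-(oxetan-3-yl)acetate | COC(=O)CC1COC1 | intermediate
3 | lithium 2-(oxetan-3-yl)acetate | [Li+].[O-]C(=O)CC1COC1 | intermediate
4 | (R)-4-benzyl-2-oxazolidinone | O=C1N[C@H](Cc2ccccc2)CO1 | starting material
5 | 2-(oxetan-3-yl)acetic pivalic anhydride | CC(C)(C)C(=O)OC(=O)CC1COC1 | intermediate (not isolated)
6 | (R)-4-benzyl-3-[2-(oxetan-3-yl)acetyl]oxazolidin-2-one | O=C(CC1COC1)N1C(=O)OC[C@H]1Cc1ccccc1 | intermediate
7 | 4-hydroxybenzaldehyde | O=Cc1ccc(O)cc1 | starting material
8 | 4-(triisopropylsilyloxy)benzaldehyde | O=Cc1ccc(O[Si](C(C)C)(C(C)C)C(C)C)cc1 | intermediate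
9 | dibutylboron (Z)-enolate of 6 | CCCCB(CCCC)O/C(=C\C1COC1)N1C(=O)OC[C@H]1Cc1ccccc1 | intermediate (not isolated)
10 | dibutylboron aldolate of 11 | CCCCB(CCCC)O[C@@H](c1ccc(O[Si](C(C)C)(C(C)C)C(C)C)cc1)[C@@H](C1COC1)C(=O)N1C(=O)OC[C@H]1Cc1ccccc1 | intermediate (not isolated)
11 | (R)-4-benzyl-3-[(2R,3R)-3-hydroxy-2-(oxetan-3-yl)-3-[4-(triisopropylsilyloxy)phenyl]propanoyl]oxazolidin-2-one | O=C([C@H](C1COC1)[C@@H](O)c1ccc(O[Si](C(C)C)(C(C)C)C(C)C)cc1)N1C(=O)OC[C@H]1Cc1ccccc1 | intermediate
12 | (1R,2S)-2-(oxetan-3-yl)-1-[4-(triisopropylsilyloxy)phenyl]propane-1,3-diol | OC[C@H](C1COC1)[C@@H](O)c1ccc(O[Si](C(C)C)(C(C)C)C(C)C)cc1 | intermediate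
13 | (2S,3R)-3-hydroxy-2-(oxetan-3-yl)-3-[4-(triisopropylsilyloxy)phenyl]propyl acetate | CC(=O)OC[C@H](C1COC1)[C@@H](O)c1ccc(O[Si](C(C)C)(C(C)C)C(C)C)cc1 | intermediate
14 | [(2R,3S,4S)-4-(hydroxymethyl)-2-[4-(triisopropylsilyloxy)phenyl]oxolan-3-yl]methyl acetate | OC[C@H]1CO[C@@H](c2ccc(O[Si](C(C)C)(C(C)C)C(C)C)cc2)[C@@H]1COC(C)=O | intermediate
15 | [(2R,3S,4R)-4-formyl-2-[4-(triisopropylsilyloxy)phenyl]oxolan-3-yl]methyl acetate | O=C[C@H]1CO[C@@H](c2ccc(O[Si](C(C)C)(C(C)C)C(C)C)cc2)[C@@H]1COC(C)=O | intermediate
16 | 4-methoxyphenylmagnesium bromide (commercial THF solution) | COc1ccc([Mg]Br)cc1 | starting material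
17 | 4-methoxyphenyltitanium triisopropoxide | COc1ccc([Ti](OC(C)C)(OC(C)C)OC(C)C)cc1 | intermediate (not isolated)
18 | [(2R,3S,4R)-4-[hydroxy(4-methoxyphenyl)methyl]-2-[4-(triisopropylsilyloxy)phenyl]oxolan-3-yl]methyl acetate (both C4a epimers) | COc1ccc(C(O)[C@H]2CO[C@@H](c3ccc(O[Si](C(C)C)(C(C)C)C(C)C)cc3)[C@@H]2COC(C)=O)cc1 | intermediate
19 | [(2R,3S,4R)-4-(4-methoxybenzoyl)-2-[4-(triisopropylsilyloxy)phenyl]oxolan-3-yl]methyl acetate | COc1ccc(C(=O)[C@H]2CO[C@@H](c3ccc(O[Si](C(C)C)(C(C)C)C(C)C)cc3)[C@@H]2COC(C)=O)cc1 | intermediate
20 | [(2R,3S,4R)-4-[(S)-hydroxy(4-methoxyphenyl)methyl]-2-[4-(triisopropylsilyloxy)phenyl]oxolan-3-yl]methyl acetate | COc1ccc([C@@H](O)[C@H]2CO[C@@H](c3ccc(O[Si](C(C)C)(C(C)C)C(C)C)cc3)[C@@H]2COC(C)=O)cc1 | intermediate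
21 | [(2R,3S,4R)-4-[(S)-acetoxy(4-methoxyphenyl)methyl]-2-[4-(triisopropylsilyloxy)phenyl]oxolan-3-yl]methyl acetate | COc1ccc([C@@H](OC(C)=O)[C@H]2CO[C@@H](c3ccc(O[Si](C(C)C)(C(C)C)C(C)C)cc3)[C@@H]2COC(C)=O)cc1 | intermediate
22 | [(2R,3S,4R)-4-[(S)-acetoxy(4-methoxyphenyl)methyl]-2-(4-hydroxyphenyl)oxolan-3-yl]methyl acetate (CNP0231272.1) | COc1ccc([C@@H](OC(C)=O)[C@H]2CO[C@@H](c3ccc(O)cc3)[C@@H]2COC(C)=O)cc1 | target

## Step count and least certain steps

Total: 14 steps. Longest linear sequence: 13 steps (steps 1–3 and 5–14, from **1** to **22**); step 4 is a one-step side branch.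

**Step 8 (key step).** The most likely failure is insufficient discrimination between the two diastereotopic oxetane methylenes: the substrate bias rests on one 1,2-interaction in the transition state, and the chiral acid may be mismatched. A secondary concern is acid-induced ionisation of the electron-rich benzylic alcohol before it can attack. The fallback sets out from **13** and returns at **19**; it gives up kinetic control of C4 and corrects it thermodynamically. The ring opening is run with an achiral acid (diphenyl phosphate, toluene), giving **14** together with its C4 epimer [(2R,3S,4R)-4-(hydroxymethyl)-2-[4-(triisopropylsilyloxy)phenyl]oxolan-3-yl]methyl acetate F1. The mixture is taken through steps 9 to 11, the minor series passing through [(2R,3S,4S)-4-formyl-2-[4-(triisopropylsilyloxy)phenyl]oxolan-3-yl]methyl acetate F2, [(2R,3S,4S)-4-[hydroxy(4-methoxyphenyl)methyl]-2-[4-(triisopropylsilyloxy)phenyl]oxolan-3-yl]methyl acetate F3 and [(2R,3S,4S)-4-(4-methoxybenzoyl)-2-[4-(triisopropylsilyloxy)phenyl]oxolan-3-yl]methyl acetate F4. The ketone mixture is then stirred with DBU in CH2Cl2, which epimerises C4 through the enolate and should funnel F4 into the more stable all-trans ketone **19**. Ring opening by β-elimination is disfavoured, because the C5–O1 bond lies in the nodal plane of the exocyclic enolate.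

**Step 5.** The most likely failure is coordination of the boron triflate to the Lewis-basic oxetane oxygen during enolisation, leading to ring opening or oligomerisation in competition with enolate formation. The fallback sets out from **3** and **8** and returns at **12**; it replaces the aldol by enolate acylation and chelation-controlled reduction.
- Salt **3** is coupled as in step 3 with (S)-4-benzyl-2-oxazolidinone to give (S)-4-benzyl-3-[2-(oxetan-3-yl)acetyl]oxazolidin-2-one F5. The opposite auxiliary is needed because acylation takes place on the enolate face opposite to that used in the boron aldol.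
- Aldehyde **8** is oxidised (NaClO2, NaH2PO4, 2-methyl-2-butene) to 4-(triisopropylsilyloxy)benzoic acid F6 and converted with oxalyl chloride into 4-(triisopropylsilyloxy)benzoyl chloride F7.
- The sodium enolate of F5 (NaN(SiMe3)2, THF, −78 °C) is C-acylated by F7 to give (S)-4-benzyl-3-[(2R)-2-(oxetan-3-yl)-3-oxo-3-[4-(triisopropylsilyloxy)phenyl]propanoyl]oxazolidin-2-one F8, whose α-centre is held against enolisation by allylic 1,3-strain.
- Reduction with Zn(BH4)2 through the zinc chelate gives the syn alcohol (S)-4-benzyl-3-[(2R,3R)-3-hydroxy-2-(oxetan-3-yl)-3-[4-(triisopropylsilyloxy)phenyl]propanoyl]oxazolidin-2-one F9.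
- LiBH4 cleavage as in step 6 gives diol **12**.

**Step 12.** The most likely failure is poor facial selectivity in hydride delivery: the smaller substituent of ketone **19** is a branched ring carbon, the aryl group is electron-rich, and the resident C4 centre may oppose the catalyst. The fallback sets out from **18** and returns at **20** and **21**; it sorts the epimers instead of reducing a ketone. Mixture **18** from step 10 is separated by chromatography. The (S)-epimer is **20** and goes on to step 13. The (R)-epimer, [(2R,3S,4R)-4-[(R)-hydroxy(4-methoxyphenyl)methyl]-2-[4-(triisopropylsilyloxy)phenyl]oxolan-3-yl]methyl acetate F10, is converted with inversion directly into acetate **21** by a Mitsunobu reaction with acetic acid (PPh3, DIAD, toluene, 0 °C). Both epimers then converge on **21**, and steps 11 and 12 fall away.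

**Step 10.** The most likely failure is loss of the C4 configuration by enolisation of the α-branched aldehyde, or attack of residual Grignard reagent on the acetate if transmetalation to titanium is incomplete. The fallback sets out from **14** and returns at **19**; it reaches the ketone without an aldehyde or a basic organometallic.
- Alcohol **14** is oxidised (2,2,6,6-tetramethylpiperidine-1-oxyl, PhI(OAc)2, MeCN/H2O) to (3R,4S,5R)-4-(acetoxymethyl)-5-[4-(triisopropylsilyloxy)phenyl]oxolane-3-carboxylic acid F11.
- F11 is converted (EtSH, EDC·HCl, 4-(dimethylamino)pyridine) into S-ethyl (3R,4S,5R)-4-(acetoxymethyl)-5-[4-(triisopropylsilyloxy)phenyl]oxolane-3-carbothioate F12.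
- F12 is coupled with 4-methoxyphenylboronic acid under neutral Liebeskind–Srogl conditions (Pd2(dba)3, tri(2-furyl)phosphine, copper thiophene-2-carboxylate, THF, 50 °C) to give ketone **19** directly.

## Further compounds

F1 | step 8 | [(2R,3S,4R)-4-(hydroxymethyl)-2-[4-(triisopropylsilyloxy)phenyl]oxolan-3-yl]methyl acetate (C4 epimer of 14) | OC[C@@H]1CO[C@@H](c2ccc(O[Si](C(C)C)(C(C)C)C(C)C)cc2)[C@@H]1COC(C)=O
F2 | step 8 | [(2R,3S,4S)-4-formyl-2-[4-(triisopropylsilyloxy)phenyl]oxolan-3-yl]methyl acetate (C4 epimer of 15) | O=C[C@@H]1CO[C@@H](c2ccc(O[Si](C(C)C)(C(C)C)C(C)C)cc2)[C@@H]1COC(C)=O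
F3 | step 8 | [(2R,3S,4S)-4-[hydroxy(4-methoxyphenyl)methyl]-2-[4-(triisopropylsilyloxy)phenyl]oxolan-3-yl]methyl acetate (C4 epimer of 18, both C4a epimers) | COc1ccc(C(O)[C@@H]2CO[C@@H](c3ccc(O[Si](C(C)C)(C(C)C)C(C)C)cc3)[C@@H]2COC(C)=O)cc1
F4 | step 8 | [(2R,3S,4S)-4-(4-methoxybenzoyl)-2-[4-(triisopropylsilyloxy)phenyl]oxolan-3-yl]methyl acetate (C4 epimer of 19) | COc1ccc(C(=O)[C@@H]2CO[C@@H](c3ccc(O[Si](C(C)C)(C(C)C)C(C)C)cc3)[C@@H]2COC(C)=O)cc1
F5 | step 5 | (S)-4-benzyl-3-[2-(oxetan-3-yl)acetyl]oxazolidin-2-one | O=C(CC1COC1)N1C(=O)OC[C@@H]1Cc1ccccc1
F6 | step 5 | 4-(triisopropylsilyloxy)benzoic acid | OC(=O)c1ccc(O[Si](C(C)C)(C(C)C)C(C)C)cc1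
F7 | step 5 | 4-(triisopropylsilyloxy)benzoyl chloride | ClC(=O)c1ccc(O[Si](C(C)C)(C(C)C)C(C)C)cc1
F8 | step 5 | (S)-4-benzyl-3-[(2R)-2-(oxetan-3-yl)-3-oxo-3-[4-(triisopropylsilyloxy)phenyl]propanoyl]oxazolidin-2-one | O=C([C@H](C1COC1)C(=O)c1ccc(O[Si](C(C)C)(C(C)C)C(C)C)cc1)N1C(=O)OC[C@@H]1Cc1ccccc1
F9 | step 5 | (S)-4-benzyl-3-[(2R,3R)-3-hydroxy-2-(oxetan-3-yl)-3-[4-(triisopropylsilyloxy)phenyl]propanoyl]oxazolidin-2-one | O=C([C@H](C1COC1)[C@@H](O)c1ccc(O[Si](C(C)C)(C(C)C)C(C)C)cc1)N1C(=O)OC[C@@H]1Cc1ccccc1
F10 | step 12 | [(2R,3S,4R)-4-[(R)-hydroxy(4-methoxyphenyl)methyl]-2-[4-(triisopropylsilyloxy)phenyl]oxolan-3-yl]methyl acetate | COc1ccc([C@H](O)[C@H]2CO[C@@H](c3ccc(O[Si](C(C)C)(C(C)C)C(C)C)cc3)[C@@H]2COC(C)=O)cc1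
F11 | step 10 | (3R,4S,5R)-4-(acetoxymethyl)-5-[4-(triisopropylsilyloxy)phenyl]oxolane-3-carboxylic acid | OC(=O)[C@H]1CO[C@@H](c2ccc(O[Si](C(C)C)(C(C)C)C(C)C)cc2)[C@@H]1COC(C)=O
F12 | step 10 | S-ethyl (3R,4S,5R)-4-(acetoxymethyl)-5-[4-(triisopropylsilyloxy)phenyl]oxolane-3-carbothioate | CCSC(=O)[C@H]1CO[C@@H](c2ccc(O[Si](C(C)C)(C(C)C)C(C)C)cc2)[C@@H]1COC(C)=O
A1 | alternative 1 | (E)-3-(4-methoxyphenyl)allyl (R)-3-methoxy-1-[4-(triisopropylsilyloxy)phenyl]prop-2-en-1-yl ether | COC=C[C@@H](OC/C=C/c1ccc(OC)cc1)c1ccc(O[Si](C(C)C)(C(C)C)C(C)C)cc1
A2 | alternative 1 | all-trans 3-(dimethoxymethyl)-4-[methoxy(4-methoxyphenyl)methyl]-2-[4-(triisopropylsilyloxy)phenyl]tetrahydrofuran (C4a epimers) | COc1ccc(C(OC)[C@H]2CO[C@@H](c3ccc(O[Si](C(C)C)(C(C)C)C(C)C)cc3)[C@@H]2C(OC)OC)cc1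
A3 | alternative 2 | (2S,3E)-2-[(R)-(4-acetoxyphenyl)(methoxymethoxy)methyl]-4-(4-methoxyphenyl)but-3-en-1-yl acetate | COCO[C@@H](c1ccc(OC(C)=O)cc1)[C@H](COC(C)=O)/C=C/c1ccc(OC)cc1
A4 | alternative 2 | O-acetyl derivative of the target (triacetate) | COc1ccc([C@@H](OC(C)=O)[C@H]2CO[C@@H](c3ccc(OC(C)=O)cc3)[C@@H]2COC(C)=O)cc1
A5 | alternative 3 | 5-[1-(4-methoxyphenyl)vinyl]-2-[4-(triisopropylsilyloxy)phenyl]-4,5-dihydro-1,3-dioxepine (configuration fixed at the future C4, acetal carbon either) | C=C(c1ccc(OC)cc1)[C@H]1COC(c2ccc(O[Si](C(C)C)(C(C)C)C(C)C)cc2)OC=C1
A6 | alternative 3 | all-trans 4-[1-(4-methoxyphenyl)vinyl]-2-[4-(triisopropylsilyloxy)phenyl]tetrahydrofuran-3-carbaldehyde | COc1ccc(C(=C)[C@H]2CO[C@@H](c3ccc(O[Si](C(C)C)(C(C)C)C(C)C)cc3)[C@@H]2C=O)cc1
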